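The plan cuts ring B at its C4–C5 bond and traces it back to a four-membered ring. Ring B has para oxygens at C2 and C5, the ring A ether at C1, a further oxygen at C3 and hydrogens at C4 and C6: the exact imprint of a 4-alkenyl-4-oxycyclobutenone ring expansion. Heating the precursor, a 3-(2,4,6-trimethoxyphenoxy)cyclobutenone whose C4 carries a silyloxy and a 1-methoxyvinyl group, should build ring B in one operation with the crowded A–O–B ether already in place, C5–OH free and C2–O still masked. Methylation, desilylation, one copper-catalysed union with a ring C–D–E iodide and global demethylation then finish the pentamer.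

Key step: step 5

Remark: the target has no stereocentre; rings run from A (2,4,6-trihydroxyphenoxy end) to E (3,4,5-trihydroxyphenoxy end), numbered ring B C1 (O–A), C2 (O–C), C3/C5 (OH); ring C C1 (O–B), C3/C5 (OH), C4 (O–D); ring D C1 (O–C), C2 (O–E), C3–C5 (OH); all phenols travel as methyl ethers and the cyclobutenone carbinol as its TBS ether, so the two para oxygens of ring B are told apart by construction and not by a selective alkylation.

Step 1
Reactants: 1 diisopropyl squarate
Product: 3 3-isopropoxycyclobut-3-ene-1,2-dione (isopropyl semisquarate), via hydroxycyclobutenone 2 (not isolated)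
Conditions: LiAlH(OtBu)3, THF, −78 to −20 °C; 1 M HCl work-up; then conc. HCl (cat.), CH2Cl2, rt
Reagents that add atoms: none
Why: A 1,2-hydride reduction of one squarate carbonyl gives the racemic carbinol 2, and acid-catalysed allylic ionisation with loss of isopropanol then erases that centre and delivers the semisquarate, the established reductive entry from dialkyl squarates.

Step 2
Reactants: 3 isopropyl semisquarate
Product: 4 3-hydroxycyclobut-3-ene-1,2-dione (semisquaric acid)
Conditions: 2 M HCl, H2O/THF, 45 °C; evaporate, toluene azeotrope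
Reagents that add atoms: water, O
Why: Acid-catalysed vinylogous ester hydrolysis (addition–elimination of water at C3) should be clean, and the strong, water-soluble acid is obtained simply by evaporation because no metal salts are present.

Step 3
Reactants: 4 semisquaric acid; 5 2,4,6-trimethoxyphenol
Product: 7 3-(2,4,6-trimethoxyphenoxy)cyclobut-3-ene-1,2-dione (aryl semisquarate), via semisquaric chloride 6 (not isolated)
Conditions: (COCl)2 (1.05 equiv), DMF (cat.), CH2Cl2, 0 °C to rt; volatiles off at 0 °C; then 5, i-Pr2NEt, CH2Cl2, −40 to 0 °C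
Reagents that add atoms: oxalyl chloride, O=C(Cl)C(Cl)=O (chlorine of 6 only; nothing of it remains in 7)
Why: Vilsmeier-type chlorination turns the vinylogous acid into its chloride, and vinylogous acyl substitution (addition–elimination at C3) by the di-ortho-substituted phenol then forms the A–O–B oxygen bridge far more easily than any arylation of that phenol could.

Step 4
Reactants: 7 aryl semisquarate; 8 methyl vinyl ether
Product: 11 4-[(tert-butyldimethylsilyl)oxy]-4-(1-methoxyvinyl)-3-(2,4,6-trimethoxyphenoxy)cyclobut-2-en-1-one (racemic; TBS ether of the 4-hydroxy carbinol), via 1-methoxyvinyllithium 9 (not isolated), via lithium alkoxide 10 (not isolated)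
Conditions: 8 (excess), t-BuLi, THF, −78 to 0 °C; cannulate into 7, THF, −78 °C; TBSOTf, −78 to −30 °C; NaHCO3 aq.
Reagents that add atoms: tert-butyldimethylsilyl triflate, CC(C)(C)[Si](C)(C)OS(=O)(=O)C(F)(F)F; tert-butyllithium, [Li]C(C)(C)C (lithium of 9 and 10 only)
Why: α-Lithiation of the enol ether, 1,2-carbonyl addition of the hard organolithium to the C2 carbonyl (the only one outside the vinylogous ester O–C3=C4–C1=O, as with alkyl semisquarates) and O-silylation of the alkoxide give 11, whose new C4 stereocentre is formed racemic, needs no control and disappears in step 5.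

Step 5
Reactants: 11 silyloxy(methoxyvinyl)cyclobutenone
Product: 14 4-[(tert-butyldimethylsilyl)oxy]-3-methoxy-5-(2,4,6-trimethoxyphenoxy)phenol (A–B hydroquinone, C2–O silylated, C5–OH free), via dienylketene 12 (not isolated), via cyclohexadienone 13 (not isolated)
Conditions: p-xylene (0.01 M, degassed), 138 °C, Ar, base-washed glass
Reagents that add atoms: none
Why: Heat breaks the cyclobutenone C1–C4 bond in a conrotatory 4π electrocyclic opening in which the silyloxy donor turns outward and the methoxyvinyl group inward, giving the (Z)-dienylketene 12. A disrotatory 6π electrocyclisation then joins the ketene carbon (ring B C5) to the vinyl CH2 (ring B C4), closing the six-membered ring B as dienone 13, which enolises to phenol 14. This is the Moore-type rearrangement of 4-alkenyl-4-oxycyclobutenones, applied here with an aryloxy instead of the usual alkoxy group at C3. No stereocentre is created, and the racemic carbinol carbon of 11 becomes the planar C2 of ring B. The step needs outward rotation of the oxygen substituent, which its donor character secures, and because the opening is reversible and a silyl ether has no lactonisation exit, any inward-rotated ketene should simply return to 11. The two ortho methoxy groups of ring A block capture of the ketene by that ring, and the pattern O–A at C1, OTBS at C2, OMe at C3 and free OH at C5 follows from the regiochemistry fixed in step 4.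

Step 6
Reactants: 14 monosilylated A–B hydroquinone
Product: 15 tert-butyl[2,4-dimethoxy-6-(2,4,6-trimethoxyphenoxy)phenoxy]dimethylsilane
Conditions: MeI, K2CO3, acetone, rt
Reagents that add atoms: iodomethane, CI
Why: Williamson ether synthesis on the only free phenol, while the C2 silyl ether is shielded by two ortho substituents, so no choice between two hydroxyls is asked of the reagent.

Step 7
Reactants: 15 silyl ether
Product: 16 2,4-dimethoxy-6-(2,4,6-trimethoxyphenoxy)phenol (A–B phenol, B C2–OH free)
Conditions: TBAF, AcOH, THF, 0 °C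
Reagents that add atoms: none
Why: Fluoride-mediated desilylation of an aryl silyl ether is fast, and the acetic acid buffer protonates the electron-rich phenoxide at once so that it is not exposed to air as the anion.

Step 8
Reactants: 17 2,3,4-trimethoxyphenol
Product: 18 6-iodo-2,3,4-trimethoxyphenol
Conditions: NIS, MeCN, 0 °C, dark
Reagents that add atoms: N-iodosuccinimide, O=C1CCC(=O)N1I
Why: Electrophilic aromatic iodination is steered by the free hydroxyl, whose para position is blocked, to C6 (ortho to OH, para to the C3 methoxy), the same outcome as in the halogenation of 4-methoxyphenol and 3,4-dimethoxyphenol.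

Step 9
Reactants: 18 6-iodo-2,3,4-trimethoxyphenol; 19 3,4,5-trimethoxyphenylboronic acid
Product: 20 1-iodo-3,4,5-trimethoxy-2-(3,4,5-trimethoxyphenoxy)benzene (D–E iodide)
Conditions: 19 (2 equiv), Cu(OAc)2, pyridine, 4 Å MS, CH2Cl2, dry air, rt
Reagents that add atoms: none
Why: The Chan–Lam–Evans oxidative O-arylation with divalent copper runs at room temperature, accepts phenols with two ortho substituents (ortho iodine included) when the boronic acid is unhindered, and leaves the C–I bond untouched.

Step 10
Reactants: 20 D–E iodide; 21 2,6-dimethoxyphenol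
Product: 22 1-(2,6-dimethoxyphenoxy)-3,4,5-trimethoxy-2-(3,4,5-trimethoxyphenoxy)benzene (C–D–E trimer)
Conditions: CuI (10 mol%), picolinic acid (20 mol%), K3PO4, DMSO, 90 °C, Ar
Reagents that add atoms: none
Why: Ullmann-type diaryl ether synthesis with the CuI/picolinic acid system developed for ortho-substituted partners, with the crowded phenol as nucleophile and an iodide that has only one ortho substituent.

Step 11
Reactants: 22 C–D–E trimer
Product: 24 1-(4-iodo-2,6-dimethoxyphenoxy)-3,4,5-trimethoxy-2-(3,4,5-trimethoxyphenoxy)benzene (C–D–E iodide), via pinacol boronate 23 (not isolated)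
Conditions: [Ir(OMe)(cod)]2 (2 mol%), dtbpy (4 mol%), B2pin2, THF, 80 °C; evaporate; CuI (10 mol%), 1,10-phenanthroline (20 mol%), KI, MeOH/H2O, air, 80 °C
Reagents that add atoms: bis(pinacolato)diboron, CC1(C)OB(OC1(C)C)B1OC(C)(C)C(C)(C)O1 (boryl group of 23 only); potassium iodide, [K+].[I-]
Why: Sterically governed iridium-catalysed C–H borylation should pick ring C C1–H, the only aromatic C–H of 22 without an ortho substituent, and the known copper-catalysed aerobic iododeboronation exchanges boron for iodine without an electrophilic iodine source that could attack ring E.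

Step 12
Reactants: 16 A–B phenol; 24 C–D–E iodide
Product: 25 5-(6-{4-[2,4-dimethoxy-6-(2,4,6-trimethoxyphenoxy)phenoxy]-2,6-dimethoxyphenoxy}-2,3,4-trimethoxyphenoxy)-1,2,3-trimethoxybenzene (tridecamethyl ether of the target)
Conditions: CuI (20 mol%), picolinic acid (40 mol%), K3PO4, DMSO, 100 °C, Ar
Reagents that add atoms: none
Why: Ullmann-type coupling again uses the favourable polarity for a crowded diaryl ether, the hindered B C2 phenoxide as nucleophile and an aryl iodide whose two ortho positions carry only hydrogen.

Step 13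
Reactants: 25 tridecamethyl ether
Product: 26 5-(6-{4-[2,4-dihydroxy-6-(2,4,6-trihydroxyphenoxy)phenoxy]-2,6-dihydroxyphenoxy}-2,3,4-trihydroxyphenoxy)benzene-1,2,3-triol (CNP0243665.0)
Conditions: BBr3 (30 equiv), CH2Cl2, −78 °C to rt, Ar; degassed H2O, 0 °C
Reagents that add atoms: none
Why: Lewis acid-mediated aryl methyl ether cleavage, in which boron binds each methoxy oxygen and bromide removes the methyl group by SN2, should free all thirteen phenols, while the four diaryl ether bridges offer no sp3 carbon and stay intact, and the oxygen-free work-up protects the pyrogallol-type rings.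

Compound list
1 | diisopropyl squarate | CC(C)OC1=C(OC(C)C)C(=O)C1=O | starting material
2 | 4-hydroxy-2,3-diisopropoxycyclobut-2-en-1-one (racemic) | CC(C)OC1=C(OC(C)C)C(O)C1=O | intermediate
3 | 3-isopropoxycyclobut-3-ene-1,2-dione | CC(C)OC1=CC(=O)C1=O | intermediate
4 | 3-hydroxycyclobut-3-ene-1,2-dione (semisquaric acid) | OC1=CC(=O)C1=O | intermediate
5 | 2,4,6-trimethoxyphenol | COc1cc(OC)c(O)c(OC)c1 | starting material
6 | 3-chlorocyclobut-3-ene-1,2-dione (semisquaric chloride) | ClC1=CC(=O)C1=O | intermediate
7 | 3-(2,4,6-trimethoxyphenoxy)cyclobut-3-ene-1,2-dione | COc1cc(OC)c(OC2=CC(=O)C2=O)c(OC)c1 | intermediate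
8 | methyl vinyl ether | COC=C | starting material
9 | 1-methoxyvinyllithium | [Li]C(=C)OC | intermediate
10 | lithium 1-(1-methoxyvinyl)-4-oxo-2-(2,4,6-trimethoxyphenoxy)cyclobut-2-en-1-olate (racemic) | [Li]OC1(C(=C)OC)C(=O)C=C1Oc1c(OC)cc(OC)cc1OC | intermediate
11 | 4-[(tert-butyldimethylsilyl)oxy]-4-(1-methoxyvinyl)-3-(2,4,6-trimethoxyphenoxy)cyclobut-2-en-1-one (racemic) | COC(=C)C1(O[Si](C)(C)C(C)(C)C)C(=O)C=C1Oc1c(OC)cc(OC)cc1OC | intermediate
12 | (3Z)-4-[(tert-butyldimethylsilyl)oxy]-5-methoxy-3-(2,4,6-trimethoxyphenoxy)hexa-1,3,5-trien-1-one (dienylketene) | O=C=C/C(Oc1c(OC)cc(OC)cc1OC)=C(\C(=C)OC)O[Si](C)(C)C(C)(C)C | intermediate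
13 | 4-[(tert-butyldimethylsilyl)oxy]-5-methoxy-3-(2,4,6-trimethoxyphenoxy)cyclohexa-2,4-dien-1-one | O=C1C=C(Oc2c(OC)cc(OC)cc2OC)C(O[Si](C)(C)C(C)(C)C)=C(OC)C1 | intermediate
14 | 4-[(tert-butyldimethylsilyl)oxy]-3-methoxy-5-(2,4,6-trimethoxyphenoxy)phenol | COc1cc(OC)c(Oc2cc(O)cc(OC)c2O[Si](C)(C)C(C)(C)C)c(OC)c1 | intermediate
15 | tert-butyl[2,4-dimethoxy-6-(2,4,6-trimethoxyphenoxy)phenoxy]dimethylsilane | COc1cc(OC)c(Oc2cc(OC)cc(OC)c2O[Si](C)(C)C(C)(C)C)c(OC)c1 | intermediate
16 | 2,4-dimethoxy-6-(2,4,6-trimethoxyphenoxy)phenol | COc1cc(OC)c(Oc2cc(OC)cc(OC)c2O)c(OC)c1 | intermediate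
17 | 2,3,4-trimethoxyphenol | COc1ccc(O)c(OC)c1OC | starting material
18 | 6-iodo-2,3,4-trimethoxyphenol | COc1cc(I)c(O)c(OC)c1OC | intermediate
19 | 3,4,5-trimethoxyphenylboronic acid | COc1cc(B(O)O)cc(OC)c1OC | starting material
20 | 1-iodo-3,4,5-trimethoxy-2-(3,4,5-trimethoxyphenoxy)benzene | COc1cc(I)c(Oc2cc(OC)c(OC)c(OC)c2)c(OC)c1OC | intermediate
21 | 2,6-dimethoxyphenol | COc1cccc(OC)c1O | starting material
22 | 1-(2,6-dimethoxyphenoxy)-3,4,5-trimethoxy-2-(3,4,5-trimethoxyphenoxy)benzene | COc1cccc(OC)c1Oc1cc(OC)c(OC)c(OC)c1Oc1cc(OC)c(OC)c(OC)c1 | intermediate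
23 | 2-{3,5-dimethoxy-4-[3,4,5-trimethoxy-2-(3,4,5-trimethoxyphenoxy)phenoxy]phenyl}-4,4,5,5-tetramethyl-1,3,2-dioxaborolane | COc1cc(B2OC(C)(C)C(C)(C)O2)cc(OC)c1Oc1cc(OC)c(OC)c(OC)c1Oc1cc(OC)c(OC)c(OC)c1 | intermediate
24 | 1-(4-iodo-2,6-dimethoxyphenoxy)-3,4,5-trimethoxy-2-(3,4,5-trimethoxyphenoxy)benzene | COc1cc(I)cc(OC)c1Oc1cc(OC)c(OC)c(OC)c1Oc1cc(OC)c(OC)c(OC)c1 | intermediate
25 | tridecamethyl ether of the target | COc1cc(OC)c(Oc2cc(OC)cc(OC)c2Oc2cc(OC)c(Oc3cc(OC)c(OC)c(OC)c3Oc3cc(OC)c(OC)c(OC)c3)c(OC)c2)c(OC)c1 | intermediate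
26 | CNP0243665.0 | Oc1cc(O)c(Oc2cc(O)cc(O)c2Oc2cc(O)c(Oc3cc(O)c(O)c(O)c3Oc3cc(O)c(O)c(O)c3)c(O)c2)c(O)c1 | target

Total step count: 13. Longest linear sequence: 9 steps (steps 1–7, 12 and 13, from diisopropyl squarate). The C–D–E branch (steps 8–11) runs in parallel.

Steps most likely to fail

Step 4. This addition is established for alkyl semisquarates, and an aryloxide leaves more readily than an alkoxide. The vinyllithium may therefore expel the aryloxide by addition–elimination at C3, or attack the less crowded C1 carbonyl. The congested tertiary alkoxide may also be silylated incompletely. The fallback gives up the four-membered ring and uses known chemistry; it sets out from 5 and comes back at 16. Coupling of 5 with commercial 2-bromo-4,6-dimethoxybenzaldehyde (CuI, picolinic acid, K3PO4, DMSO, 90 °C), helped by the ortho formyl group, should give 2,4-dimethoxy-6-(2,4,6-trimethoxyphenoxy)benzaldehyde F1. Baeyer–Villiger oxidation with mCPBA in CH2Cl2, in which the electron-rich aryl group migrates, gives 2,4-dimethoxy-6-(2,4,6-trimethoxyphenoxy)phenyl formate F2. Methanolysis (K2CO3, MeOH) then releases 16.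

Step 5. At 138 °C, traces of acid may strip the enol ether or the silyl group. The phenol being formed may trap the ketene intermolecularly, or the bulky silyloxy group may slow the ring opening. The fallback changes the protecting-group logic to the unprotected carbinol and handles the product at the quinone level; it sets out from 10 and comes back at 16.
- Quenching 10 with aqueous NH4Cl instead of the silyl triflate gives 4-hydroxy-4-(1-methoxyvinyl)-3-(2,4,6-trimethoxyphenoxy)cyclobut-2-en-1-one F3.
- Heating the crude carbinol in degassed p-xylene gives 2-methoxy-6-(2,4,6-trimethoxyphenoxy)benzene-1,4-diol F4.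
- Oxidation with Ag2O turns this into the air-stable, purifiable 2-methoxy-6-(2,4,6-trimethoxyphenoxy)cyclohexa-2,5-diene-1,4-dione F5, and Na2S2O4 returns F4.
- One equivalent of MeI with K2CO3 in acetone should alkylate the open C5–OH in preference to the flanked C2–OH, giving 16.

Step 12. C–O bond formation may be slow at a phenoxide flanked by an aryloxy and a methoxy group, which leaves time for hydrodeiodination of the iodide and oxidative decay of the phenol. The fallback replaces the halide-based coupling by an oxidative boron-based one at room temperature; it sets out from 23 (isolated after the borylation stage of step 11) and comes back at 25. Treatment with NaIO4 and NH4OAc in acetone/water cleaves the pinacol ester to {3,5-dimethoxy-4-[3,4,5-trimethoxy-2-(3,4,5-trimethoxyphenoxy)phenoxy]phenyl}boronic acid F6. Chan–Lam–Evans coupling of this acid with 16 (Cu(OAc)2, pyridine, 4 Å MS, CH2Cl2, dry air, rt) gives 25.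

Further compounds
F1 | step 4 | 2,4-dimethoxy-6-(2,4,6-trimethoxyphenoxy)benzaldehyde | COc1cc(OC)c(Oc2cc(OC)cc(OC)c2C=O)c(OC)c1
F2 | step 4 | 2,4-dimethoxy-6-(2,4,6-trimethoxyphenoxy)phenyl formate | COc1cc(OC)c(Oc2cc(OC)cc(OC)c2OC=O)c(OC)c1
F3 | step 5 | 4-hydroxy-4-(1-methoxyvinyl)-3-(2,4,6-trimethoxyphenoxy)cyclobut-2-en-1-one (racemic) | O=C1C=C(Oc2c(OC)cc(OC)cc2OC)C1(O)C(=C)OC
F4 | step 5 | 2-methoxy-6-(2,4,6-trimethoxyphenoxy)benzene-1,4-diol | COc1cc(OC)c(Oc2cc(O)cc(OC)c2O)c(OC)c1
F5 | step 5 | 2-methoxy-6-(2,4,6-trimethoxyphenoxy)cyclohexa-2,5-diene-1,4-dione | COC1=CC(=O)C=C(Oc2c(OC)cc(OC)cc2OC)C1=O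
F6 | step 12 | {3,5-dimethoxy-4-[3,4,5-trimethoxy-2-(3,4,5-trimethoxyphenoxy)phenoxy]phenyl}boronic acid | COc1cc(B(O)O)cc(OC)c1Oc1cc(OC)c(OC)c(OC)c1Oc1cc(OC)c(OC)c(OC)c1
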